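**Retrosynthetic overview** (target numbering: ring A = C8(OOH)–C9=C11–C12(=O)–C13(Me)=C14(vinyl); ring B = C5(CH‑isopropenyl)–C6–C7–C8–C9–C10(quaternary C‑Me))
1. C8–OOH comes last, by singlet‑oxygen dearomatisation of phenol 16 at the carbon para to the C12 hydroxyl.
2. The C14 vinyl group replaces the C14 oxygen of resorcinol 12 (silylation of the less hindered O12, triflation of O14, Stille coupling).
3. Key disconnection C8–C9 and C12–C13: resorcinol 12 from open‑chain enone–enoate 9. Enabling feature: C8 is the α‑carbon of an ethyl enone (C7=C8–C14(=O)–C13H2CH3) tied through C7–C6–C5–C10 to the acrylate β‑carbon C9, and C13H2 lies 1,5 to the ester carbon C12, so a 1,3‑dinucleophile (C8/C13 around C14=O) faces a 1,3‑dielectrophile (C9/C12) across what becomes ring B.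
4. 9 comes from dialdehyde 7 by two Wittig reactions (unhindered, then hindered CHO); 7 comes from (S)‑carvone, whose ring is only a stereochemical template (C5 from the pool, C10 by methylation then anti Michael addition) and is opened by excising carvone C2.
5. Ring order: ring B (Rauhut–Currier, C8–C9), then ring A (Claisen, C12–C13, aromatisation) in the same flask; no ring of the target exists before the key step.

Key step: step 7

Remark: centres that are later planarised or excised (C6 of 2 and 3, the epoxide carbons, the carbinol of 5, the triol centres of 6, C9 of 10) are carried as mixtures and drawn as the expected major isomer or left open. Steps 1–4 use carvone numbering. The keto ylide of step 5 is used as purchased or made from 1‑bromobutan‑2‑one and PPh3.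

**Step 1**
Reactants: 1 (S)-(+)-carvone
Product: 2 (5S,6R)-2,6-dimethyl-5-(prop-1-en-2-yl)cyclohex-2-en-1-one (trans-6-methylcarvone, minor C6 epimer carried along)
Conditions: LDA, THF, −78 °C; MeI, −78 → 0 °C
Reagents that add atoms: iodomethane, CI
Why: Kinetic deprotonation of the enone at the α′-CH2 and C-methylation of the cross-conjugated lithium enolate (enolate alkylation), mainly anti to the isopropenyl group; the C6 configuration does not matter because C6 is planarised again in step 3.

**Step 2**
Reactants: 2 trans-6-methylcarvone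
Product: 3 6-methylcarvone 2,3-epoxide (1,3-dimethyl-4-(prop-1-en-2-yl)-7-oxabicyclo[4.1.0]heptan-2-one, epoxide anti to isopropenyl)
Conditions: 30% H2O2, NaOH (cat.), MeOH, 0 °C
Reagents that add atoms: hydrogen peroxide, OO
Why: Weitz–Scheffer nucleophilic epoxidation attacks only the electron-poor enone C=C and spares the isopropenyl group, and it removes the enone that would otherwise let an acrylate adduct close by a second Michael addition; the epoxide configuration is not used later.

**Step 3**
Reactants: 3 6-methylcarvone 2,3-epoxide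
Product: 4 methyl 3-[1,3-dimethyl-2-oxo-4-(prop-1-en-2-yl)-7-oxabicyclo[4.1.0]heptan-3-yl]propanoate (3-methyl cis and propanoate arm trans to the 4-isopropenyl group)
Conditions: methyl acrylate, KOtBu (0.2 equiv), t-BuOH/THF, 0 °C → rt
Reagents that add atoms: methyl acrylate, C=CC(=O)OC
Why: C6 is the only enolisable position of 3, so catalytic tert-butoxide gives a single enolate whose Michael addition to the acrylate should occur anti to the adjacent isopropenyl group, setting the quaternary centre (future C10) from both C6 epimers.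

**Step 4**
Reactants: 4 epoxy keto ester
Product: 7 methyl (4R,5R)-4-formyl-4,6-dimethyl-5-(2-oxoethyl)hept-6-enoate, via epoxy alcohol 5 (not isolated), via triol 6 (not isolated)
Conditions: NaBH4, CeCl3·7H2O, MeOH, −20 °C; then H5IO6, THF/H2O, 0 °C → rt
Reagents that add atoms: none
Why: Borohydride reduces the ketone and periodic acid then hydrolyses the epoxide and cleaves both C–C bonds of the 1,2,3-triol (Malaprade cleavage), excising C2 with its methyl as acetic acid and leaving the two aldehydes, the isopropenyl group and both stereocentres intact; running both events in one flask should leave the δ-hydroxy ester no time to lactonise.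

**Step 5**
Reactants: 7 dialdehyde
Product: 8 methyl (4R,5R,7E)-4-formyl-4-methyl-9-oxo-5-(prop-1-en-2-yl)undec-7-enoate
Conditions: Ph3P=CHC(O)Et (1.05 equiv), CH2Cl2, 0 °C → rt
Reagents that add atoms: 1-(triphenyl-λ5-phosphanylidene)butan-2-one, CCC(=O)C=P(c1ccccc1)(c1ccccc1)c1ccccc1
Why: The stabilised keto ylide (Wittig olefination, E-selective) should react with the unhindered CH2–CHO much faster than with the aldehyde on the quaternary carbon, installing the ethyl enone (future C7=C8–C14(=O)–C13).

**Step 6**
Reactants: 8 enone aldehyde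
Product: 9 methyl (4S,5R,7E)-4-[(1E)-3-methoxy-3-oxoprop-1-en-1-yl]-4-methyl-9-oxo-5-(prop-1-en-2-yl)undec-7-enoate
Conditions: Ph3P=CHCO2Me (3 equiv), toluene, 90 °C
Reagents that add atoms: methyl (triphenyl-λ5-phosphanylidene)acetate, COC(=O)C=P(c1ccccc1)(c1ccccc1)c1ccccc1
Why: The non-enolisable neopentyl-type aldehyde is olefinated with the stabilised ester ylide under neutral conditions at higher temperature (Wittig, E-selective), giving the acrylate arm (future C9=C11–C12) without disturbing the enone.

**Step 7**
Reactants: 9 enone–enoate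
Product: 12 methyl 3-[(1R,2R)-5,7-dihydroxy-1,6-dimethyl-2-(prop-1-en-2-yl)-1,2,3,4-tetrahydronaphthalen-1-yl]propanoate, via Rauhut–Currier cyclohexene 10 (not isolated), via alkylidene dione 11 (not isolated)
Conditions: PBu3 (0.3 equiv), t-AmOH (0.02 M), 40 °C, Ar; then NaOMe (5 equiv), MeOH, 65 °C; then 1 M HCl
Reagents that add atoms: none
Why: The phosphine adds to the enone β-carbon C7 (more electrophilic than the enoate) and the resulting enolate carbon C8 closes 6-exo-trig onto the enoate β-carbon C9, after which proton transfer and loss of phosphine restore the C7=C8 enone; this is the intramolecular Rauhut–Currier reaction of a tethered enone–enoate and it closes ring B. Methoxide then forms the ethyl-ketone enolate at C13, which acylates the C12 ester in a 6-exo-trig Claisen closure of ring A, the classical cyclisation of a δ-keto ester to a 2-alkylcyclohexane-1,3-dione. The 4-alkylidene-1,3-dione 11 is an isoaromatic tautomer of a resorcinol, so a 1,3-proton shift from C9 to C7 (base, completed on acidification) moves the C7=C8 bond into ring A and the sequence ends irreversibly at the arene. No stereocentre formed here survives: C9 arises as a mixture and is erased on aromatisation, E/Z isomers of either olefin converge, and the non-enolisable C5 and C10 are untouched. The step needs chemoselectivity, and the tether supplies it: only the C8→C9 and C13→C12 pairings give six-membered rings from the ketone-derived nucleophiles (C13 onto the C3 propanoate would be eight-membered), and any ester–ester Dieckmann or aldol by-product is reversible under NaOMe/MeOH and should drain to the aromatic sink.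

**Step 8**
Reactants: 12 resorcinol
Product: 13 methyl 3-[(1R,2R)-5-hydroxy-1,6-dimethyl-2-(prop-1-en-2-yl)-7-{[tri(propan-2-yl)silyl]oxy}-1,2,3,4-tetrahydronaphthalen-1-yl]propanoate
Conditions: TIPSCl (1.1 equiv), imidazole, DMF, 0 °C → rt
Reagents that add atoms: chlorotri(propan-2-yl)silane, CC(C)[Si](Cl)(C(C)C)C(C)C
Why: The bulky silyl chloride should discriminate the two phenols sterically, since the C12 hydroxyl has one ortho hydrogen whereas the C14 hydroxyl is flanked by the C13 methyl and the ring-B CH2 (O-silylation).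

**Step 9**
Reactants: 13 mono-TIPS ether
Product: 14 methyl 3-[(1R,2R)-1,6-dimethyl-2-(prop-1-en-2-yl)-5-[(trifluoromethanesulfonyl)oxy]-7-{[tri(propan-2-yl)silyl]oxy}-1,2,3,4-tetrahydronaphthalen-1-yl]propanoate
Conditions: Tf2O, pyridine, CH2Cl2, 0 °C
Reagents that add atoms: trifluoromethanesulfonic anhydride, O=S(=O)(OS(=O)(=O)C(F)(F)F)C(F)(F)F
Why: O-Sulfonylation of the remaining hindered phenol by a small, very reactive electrophile turns the C14 oxygen that activated the key step into a leaving group.

**Step 10**
Reactants: 14 aryl triflate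
Product: 15 methyl 3-[(1R,2R)-5-ethenyl-1,6-dimethyl-2-(prop-1-en-2-yl)-7-{[tri(propan-2-yl)silyl]oxy}-1,2,3,4-tetrahydronaphthalen-1-yl]propanoate
Conditions: tributyl(vinyl)stannane, Pd(PPh3)4 (cat.), LiCl, 1,4-dioxane, 100 °C
Reagents that add atoms: tributyl(ethenyl)stannane, C=C[Sn](CCCC)(CCCC)CCCC
Why: Stille cross-coupling of an aryl triflate (LiCl-promoted) replaces the C14 oxygen by the vinyl group; the ester, silyl ether and isopropenyl group are inert to Pd(0).

**Step 11**
Reactants: 15 silyl-protected vinyl arene
Product: 16 methyl 3-[(1R,2R)-5-ethenyl-7-hydroxy-1,6-dimethyl-2-(prop-1-en-2-yl)-1,2,3,4-tetrahydronaphthalen-1-yl]propanoate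
Conditions: TBAF, AcOH, THF, 0 °C
Reagents that add atoms: none
Why: Fluoride cleaves the aryl silyl ether (driven by Si–F bond formation) under buffered conditions that spare the methyl ester and the styrene.

**Step 12**
Reactants: 16 phenol
Product: 17 trigonochinene C, methyl 3-[(1R,2R,4aR)-5-ethenyl-4a-hydroperoxy-1,6-dimethyl-7-oxo-2-(prop-1-en-2-yl)-1,2,3,4,4a,7-hexahydronaphthalen-1-yl]propanoate
Conditions: O2, rose bengal (cat.), visible light, MeOH/CH2Cl2, −10 °C
Reagents that add atoms: dioxygen, O=O
Why: Singlet oxygen adds to the electron-rich phenol at C8, para to the hydroxyl, and proton transfer gives the 4-hydroperoxycyclohexa-2,5-dienone (photooxygenation of a para-alkylphenol to a p-peroxyquinol); C8 is set by substrate control, attack being expected on the face opposite the C10 propanoate arm (cis to the C10 methyl), and the 1,1-disubstituted and styrenic alkenes should react much more slowly than the phenol.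

**Compound list**
1 | (S)-(+)-carvone | CC1=CC[C@H](C(=C)C)CC1=O | starting material
2 | (5S,6R)-2,6-dimethyl-5-(prop-1-en-2-yl)cyclohex-2-en-1-one | CC1=CC[C@H](C(=C)C)[C@@H](C)C1=O | intermediate
3 | 6-methylcarvone 2,3-epoxide (epoxide anti to isopropenyl) | C[C@]12O[C@H]1C[C@H](C(=C)C)[C@@H](C)C2=O | intermediate
4 | methyl 3-[1,3-dimethyl-2-oxo-4-(prop-1-en-2-yl)-7-oxabicyclo[4.1.0]heptan-3-yl]propanoate (3-Me cis to isopropenyl) | C[C@]12O[C@H]1C[C@H](C(=C)C)[C@@](C)(CCC(=O)OC)C2=O | intermediate
5 | epoxy alcohol from 4 (carbinol epimers) | C[C@]12O[C@H]1C[C@H](C(=C)C)[C@@](C)(CCC(=O)OC)C2O | intermediate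
6 | 1,2,3-triol from 5 (triol centres unassigned) | CC1(O)C(O)C[C@H](C(=C)C)[C@@](C)(CCC(=O)OC)C1O | intermediate
7 | methyl (4R,5R)-4-formyl-4,6-dimethyl-5-(2-oxoethyl)hept-6-enoate | O=CC[C@H](C(=C)C)[C@@](C=O)(C)CCC(=O)OC | intermediate
8 | methyl (4R,5R,7E)-4-formyl-4-methyl-9-oxo-5-(prop-1-en-2-yl)undec-7-enoate | CCC(=O)/C=C/C[C@H](C(=C)C)[C@@](C=O)(C)CCC(=O)OC | intermediate
9 | methyl (4S,5R,7E)-4-[(1E)-3-methoxy-3-oxoprop-1-en-1-yl]-4-methyl-9-oxo-5-(prop-1-en-2-yl)undec-7-enoate | CCC(=O)/C=C/C[C@H](C(=C)C)[C@@](/C=C/C(=O)OC)(C)CCC(=O)OC | intermediate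
10 | methyl 3-[2-(2-methoxy-2-oxoethyl)-1-methyl-3-propanoyl-6-(prop-1-en-2-yl)cyclohex-3-en-1-yl]propanoate (1-Me cis to 6-isopropenyl, C2 epimers) | CCC(=O)C1=CC[C@H](C(=C)C)[C@@](C)(CCC(=O)OC)C1CC(=O)OC | intermediate
11 | methyl 3-[1,6-dimethyl-5,7-dioxo-2-(prop-1-en-2-yl)-1,2,3,5,6,7,8,8a-octahydronaphthalen-1-yl]propanoate (C6/C8a epimers) | CC1C(=O)CC2C(=CC[C@H](C(=C)C)[C@@]2(C)CCC(=O)OC)C1=O | intermediate
12 | methyl 3-[(1R,2R)-5,7-dihydroxy-1,6-dimethyl-2-(prop-1-en-2-yl)-1,2,3,4-tetrahydronaphthalen-1-yl]propanoate | Oc1c(C)c(O)cc2c1CC[C@H](C(=C)C)[C@@]2(C)CCC(=O)OC | intermediate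
13 | methyl 3-[(1R,2R)-5-hydroxy-1,6-dimethyl-2-(prop-1-en-2-yl)-7-{[tri(propan-2-yl)silyl]oxy}-1,2,3,4-tetrahydronaphthalen-1-yl]propanoate | Oc1c(C)c(O[Si](C(C)C)(C(C)C)C(C)C)cc2c1CC[C@H](C(=C)C)[C@@]2(C)CCC(=O)OC | intermediate
14 | methyl 3-[(1R,2R)-1,6-dimethyl-2-(prop-1-en-2-yl)-5-[(trifluoromethanesulfonyl)oxy]-7-{[tri(propan-2-yl)silyl]oxy}-1,2,3,4-tetrahydronaphthalen-1-yl]propanoate | O=S(=O)(Oc1c(C)c(O[Si](C(C)C)(C(C)C)C(C)C)cc2c1CC[C@H](C(=C)C)[C@@]2(C)CCC(=O)OC)C(F)(F)F | intermediate
15 | methyl 3-[(1R,2R)-5-ethenyl-1,6-dimethyl-2-(prop-1-en-2-yl)-7-{[tri(propan-2-yl)silyl]oxy}-1,2,3,4-tetrahydronaphthalen-1-yl]propanoate | C=Cc1c(C)c(O[Si](C(C)C)(C(C)C)C(C)C)cc2c1CC[C@H](C(=C)C)[C@@]2(C)CCC(=O)OC | intermediate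
16 | methyl 3-[(1R,2R)-5-ethenyl-7-hydroxy-1,6-dimethyl-2-(prop-1-en-2-yl)-1,2,3,4-tetrahydronaphthalen-1-yl]propanoate | C=Cc1c(C)c(O)cc2c1CC[C@H](C(=C)C)[C@@]2(C)CCC(=O)OC | intermediate
17 | trigonochinene C | C=CC1=C(C)C(=O)C=C2[C@]1(OO)CC[C@H](C(=C)C)[C@@]2(C)CCC(=O)OC | target

**Total step count:** 12. **Longest linear sequence:** 12 steps (fully linear from (S)-carvone).

**Steps most likely to fail**

Step 7. Conjugate addition onto C9, which sits next to the quaternary C10, may be slow enough for the phosphonium enolate to isomerise the enone or oligomerise, and in the base stage ester–ester Dieckmann closure may compete with the ring-A Claisen or the final prototropic shift may stall. The fallback sets out from 9 and returns at 12, and makes the C8–C9 bond reductively instead of catalytically. Stryker's reagent ([(Ph3P)CuH]6, toluene, rt) reduces the enone and the copper enolate closes onto the enoate (reductive Michael cyclisation) to give the saturated keto diester F1. NaOMe in MeOH at reflux then effects the Claisen cyclisation to the bicyclic 2-methylcyclohexane-1,3-dione F2, and dehydrogenation (catalytic I2, DMSO, 80 °C) aromatises F2 to resorcinol 12.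

Step 12. The two faces of C8 may be poorly differentiated, and ene reaction at the isopropenyl group or [4+2] addition across the styrene may compete. The fallback sets out from 16 and returns at 16, and replaces reliance on facial control by recycling. The unwanted C8 epimer, 8-epi-hydroperoxide F3, is separated, reduced with PPh3 to the p-quinol F4, and re-aromatised with Zn/AcOH to phenol 16, which is resubmitted to the photooxygenation.

Step 3. Base-induced rearrangement of the α,β-epoxy ketone (Favorskii-type ring contraction or epoxide opening) may outrun the Michael addition, or the acrylate may not add cleanly anti to the isopropenyl group. The fallback sets out from 2 and returns at 4, and reverses the order of events. The kinetic lithium enolate of 2 (LDA, THF, −78 °C) is added to methyl acrylate and quenched cold with AcOH, before the ester enolate can close onto the enone, giving the enone ester F5. Weitz–Scheffer epoxidation (H2O2, NaOH, MeOH, 0 °C) then gives 4.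

**Further compounds**
F1 | step 7 | methyl 3-[2-(2-methoxy-2-oxoethyl)-1-methyl-3-propanoyl-6-(prop-1-en-2-yl)cyclohexyl]propanoate (C2/C3 epimers) | CCC(=O)C1CC[C@H](C(=C)C)[C@@](C)(CCC(=O)OC)C1CC(=O)OC
F2 | step 7 | methyl 3-[1,6-dimethyl-5,7-dioxo-2-(prop-1-en-2-yl)decahydronaphthalen-1-yl]propanoate (ring-fusion and C6 epimers) | CC1C(=O)CC2C(CC[C@H](C(=C)C)[C@@]2(C)CCC(=O)OC)C1=O
F3 | step 12 | 8-epi-trigonochinene C (4aS hydroperoxide) | C=CC1=C(C)C(=O)C=C2[C@@]1(OO)CC[C@H](C(=C)C)[C@@]2(C)CCC(=O)OC
F4 | step 12 | 8-epi p-quinol (4aS alcohol corresponding to F3) | C=CC1=C(C)C(=O)C=C2[C@@]1(O)CC[C@H](C(=C)C)[C@@]2(C)CCC(=O)OC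
F5 | step 3 | methyl 3-[1,3-dimethyl-2-oxo-6-(prop-1-en-2-yl)cyclohex-3-en-1-yl]propanoate (1-Me cis to 6-isopropenyl) | CC1=CC[C@H](C(=C)C)[C@@](C)(CCC(=O)OC)C1=O
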